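**Plan**
- Enabling feature: C4 of ring C is a ketone carbon held between C4a of ring A and the oxygen-bearing C3. It can therefore enter as carbon monoxide between a ring A aryl iodide and an enolate that already carries O3, C2 and ring B.
- Retrosynthesis: the 5-O-methyl bond and the O1–C2 bond are cut first (demethylation, cyclodehydration), then C4–C4a and C4–C3 together. The ketone is then cut at its aryl–acyl bond and the iodide at C–I.
- Forward: the iodide and the α-benzyloxy ketone are made separately and joined with CO to the open 1,3-diketone. Ring C, the only ring formed, closes afterwards through O1–C2, and the 5-hydroxyl is freed last.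
- Stereochemistry: the target is achiral. The single stereocentre of the open diketone is racemic and enolizable and becomes the trigonal C3.

Key step: step 4

Remark: flavone locants (O1, C2, C3, C4, C4a, C5 to C8, C8a; ring B primed) are used from the diketone onward, and compounds 1, 3, 5 and 8 are taken as purchasable.

**Step 1**
Reactants: 1 1,2,3,5-tetramethoxybenzene
Product: 2 2-iodo-1,3,4,5-tetramethoxybenzene (1-iodo-2,3,4,6-tetramethoxybenzene)
Conditions: NIS (1.05 equiv), CF3CO2H (0.1 equiv), MeCN, 0 °C → rt, dark
Reagents that add atoms: N-iodosuccinimide, O=C1CCC(=O)N1I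
Why: Electrophilic aromatic iodination; the two free positions of 1 are equivalent by symmetry and each lies between two methoxyls, so one mono-iodide should form, and the iodine then deactivates and shields the ring against a second substitution.

**Step 2**
Reactants: 3 benzyloxyacetyl chloride
Product: 4 2-(benzyloxy)-N-methoxy-N-methylacetamide
Conditions: MeNHOMe·HCl (1.1 equiv), Et3N (2.3 equiv), CH2Cl2, 0 °C → rt
Reagents that add atoms: N,O-dimethylhydroxylamine hydrochloride, CNOC.Cl
Why: N-Acylation of the hydroxylamine by the acid chloride (Weinreb amide formation), to which the benzyl ether is inert.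

**Step 3**
Reactants: 5 5-bromo-1,2,3-trimethoxybenzene; 4 2-(benzyloxy)-N-methoxy-N-methylacetamide
Product: 7 2-(benzyloxy)-1-(3,4,5-trimethoxyphenyl)ethan-1-one, via arylmagnesium bromide 6 (not isolated)
Conditions: Mg turnings, I2 (cat.), THF, 50 °C; then 4, THF, 0 °C → rt; 1 M HCl work-up
Reagents that add atoms: none
Why: Grignard formation followed by Weinreb ketone synthesis; the magnesium chelate of the tetrahedral adduct persists until work-up, so addition should stop at the ketone.

**Step 4**
Reactants: 2 2-iodo-1,3,4,5-tetramethoxybenzene; 8 carbon monoxide; 7 2-(benzyloxy)-1-(3,4,5-trimethoxyphenyl)ethan-1-one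
Product: 9 2-(benzyloxy)-1-(2,3,4,6-tetramethoxyphenyl)-3-(3,4,5-trimethoxyphenyl)propane-1,3-dione
Conditions: Pd(dba)2 (5 mol %), Xantphos (5 mol %), MgCl2 (2 equiv), Et3N (3 equiv), CO (1 atm), 1,4-dioxane, 80 °C; 1 M HCl work-up
Reagents that add atoms: none
Why: Zerovalent palladium (from Pd(dba)2 and Xantphos) adds oxidatively to the C–I bond of 2, CO inserts to give an aroyl complex of divalent palladium, and the magnesium enolate of 7 (soft enolization with MgCl2 and Et3N) is C-acylated by it through attack at palladium and C–C reductive elimination, which forms C4a–C4 and C4–C3 in one operation and returns zerovalent palladium. The closest known reaction is the palladium-catalysed carbonylative α-arylation of aryl ketones with aryl iodides to 1,3-diketones. No ring closes here; ring C is closed in step 5. The one new stereocentre, the benzyloxy-bearing carbon between the two carbonyls, forms racemic, is enolizable and ends as the trigonal C3, so it needs no control. The step needs acylation to win over direct α-arylation and O-acylation: the two ortho methoxyls of 2 hinder coupling at the aryl–palladium stage but not CO insertion, the CO atmosphere and the wide bite angle of Xantphos favour the acyl complex and its reductive elimination, and magnesium chelation between the enolate oxygen and the benzyloxy oxygen steers the carbon terminus to the acyl group and holds the product as a stable diketonate.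

**Step 5**
Reactants: 9 2-(benzyloxy)-1-(2,3,4,6-tetramethoxyphenyl)-3-(3,4,5-trimethoxyphenyl)propane-1,3-dione
Product: 11 3-hydroxy-5,7,8-trimethoxy-2-(3,4,5-trimethoxyphenyl)-4H-chromen-4-one, via free hydroxy diketone 10 (not isolated)
Conditions: BCl3 (1 M in CH2Cl2, 4 equiv), C6HMe5 (3 equiv), CH2Cl2, −78 → 0 °C; aqueous work-up; then conc. HCl (cat.), EtOH, 70 °C
Reagents that add atoms: none
Why: Lewis-acid ether cleavage followed by acid-catalysed cyclodehydration: BCl3 should remove the benzyl group (its cation being caught by pentamethylbenzene before it can alkylate C6 of ring A) and, through chelation to the ring A carbonyl, the ortho methyl ether crowded between the acyl group and the neighbouring methoxyl, which is the one lost when this ring is acylated under Lewis-acid conditions, the resulting aryloxyboron chelate then protecting the second ortho methoxyl, after which the freed phenol adds to the ring B ketone and the hemiketal loses water to give the pyranone with O3 already in place.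

**Step 6**
Reactants: 11 3-hydroxy-5,7,8-trimethoxy-2-(3,4,5-trimethoxyphenyl)-4H-chromen-4-one
Product: 12 3,5-dihydroxy-7,8-dimethoxy-2-(3,4,5-trimethoxyphenyl)-4H-chromen-4-one
Conditions: BCl3 (1 M in CH2Cl2, 3 equiv), CH2Cl2, −20 → 0 °C; then 1 M HCl, rt
Reagents that add atoms: none
Why: Chelation-controlled aryl methyl ether cleavage: of the six methoxyls only the one at C5 is peri to the C4 carbonyl and can close a six-membered boron chelate, so BCl3 at low temperature should cleave it selectively, as is usual for 5-methoxyflavones.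

**Compound list**
1 | 1,2,3,5-tetramethoxybenzene | COc1cc(OC)c(OC)c(OC)c1 | starting material
2 | 2-iodo-1,3,4,5-tetramethoxybenzene (1-iodo-2,3,4,6-tetramethoxybenzene) | COc1cc(OC)c(I)c(OC)c1OC | intermediate
3 | benzyloxyacetyl chloride | O=C(Cl)COCc1ccccc1 | starting material
4 | 2-(benzyloxy)-N-methoxy-N-methylacetamide | CON(C)C(=O)COCc1ccccc1 | intermediate
5 | 5-bromo-1,2,3-trimethoxybenzene | COc1cc(Br)cc(OC)c1OC | starting material
6 | 3,4,5-trimethoxyphenylmagnesium bromide | COc1cc([Mg]Br)cc(OC)c1OC | intermediate (not isolated)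
7 | 2-(benzyloxy)-1-(3,4,5-trimethoxyphenyl)ethan-1-one | COc1cc(C(=O)COCc2ccccc2)cc(OC)c1OC | intermediate
8 | carbon monoxide | [C-]#[O+] | starting material
9 | 2-(benzyloxy)-1-(2,3,4,6-tetramethoxyphenyl)-3-(3,4,5-trimethoxyphenyl)propane-1,3-dione (racemic, enolizable) | COc1cc(OC)c(C(=O)C(OCc2ccccc2)C(=O)c2cc(OC)c(OC)c(OC)c2)c(OC)c1OC | intermediate
10 | 2-hydroxy-1-(2-hydroxy-3,4,6-trimethoxyphenyl)-3-(3,4,5-trimethoxyphenyl)propane-1,3-dione (racemic, in equilibrium with its cyclic hemiketal) | COc1cc(OC)c(C(=O)C(O)C(=O)c2cc(OC)c(OC)c(OC)c2)c(O)c1OC | intermediate (not isolated)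
11 | 3-hydroxy-5,7,8-trimethoxy-2-(3,4,5-trimethoxyphenyl)-4H-chromen-4-one | COc1cc(-c2oc3c(OC)c(OC)cc(OC)c3c(=O)c2O)cc(OC)c1OC | intermediate
12 | 3,5-dihydroxy-7,8-dimethoxy-2-(3,4,5-trimethoxyphenyl)-4H-chromen-4-one (3,5-dihydroxy-7,8,3',4',5'-pentamethoxyflavone) | COc1cc(-c2oc3c(OC)c(OC)cc(O)c3c(=O)c2O)cc(OC)c1OC | target

**Step count and risks**
Total step count: 6. Longest linear sequence: 5 steps (3 → 4 → 7 → 9 → 11 → 12; the branch from 1 is 4 steps).

Steps most likely to fail:

Step 4. The aroyl–palladium intermediate may be taken up too slowly by the hindered, chelated enolate. Direct α-arylation without CO, O-acylation to the enol ester or reduction of the iodide could then take over. The fallback builds the same diketone by aldol addition and oxidation and sets out from 1 and 7. Vilsmeier–Haack formylation of 1 (POCl3, DMF) should give 2,3,4,6-tetramethoxybenzaldehyde F1. The lithium enolate of 7 (LiN(iPr)2, THF, −78 °C) adds to it to give 2-(benzyloxy)-3-hydroxy-3-(2,3,4,6-tetramethoxyphenyl)-1-(3,4,5-trimethoxyphenyl)propan-1-one F2 as a mixture of diastereomers. Dess–Martin periodinane in CH2Cl2 then oxidises the carbinol, and the route is rejoined at 9.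

Step 5. Regiocontrol in the Lewis-acid demethylation may be lost: cleavage of the other ortho methyl ether, or of both, would lead after ring closure into the 5,6,7-oxygenated series. Ring A may also be benzylated by the released cation, and the free hydroxy diketone may fragment by retro-Claisen cleavage during the acid treatment. The fallback fixes the O1 phenol on a simple ketone and introduces O3 last; it sets out from 1. Friedel–Crafts acetylation with AcCl and AlCl3 in Et2O, which goes with loss of the crowded ortho methyl group, should give 1-(2-hydroxy-3,4,6-trimethoxyphenyl)ethan-1-one F3. Claisen–Schmidt condensation with 3,4,5-trimethoxybenzaldehyde (KOH, EtOH) gives (E)-1-(2-hydroxy-3,4,6-trimethoxyphenyl)-3-(3,4,5-trimethoxyphenyl)prop-2-en-1-one F4. I2 (cat.) in DMSO at 130 °C closes and dehydrogenates it to 5,7,8-trimethoxy-2-(3,4,5-trimethoxyphenyl)-4H-chromen-4-one F5. Dimethyldioxirane in acetone/CH2Cl2 epoxidises the C2–C3 double bond to 2,3-epoxy-5,7,8-trimethoxy-2-(3,4,5-trimethoxyphenyl)chroman-4-one F6. TsOH (cat.) opens the epoxide to the 3-hydroxyflavone, and the route is rejoined at 11.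

Step 6. Over-demethylation may occur at the central 4'-methoxyl of ring B or at the vicinal 7,8-pair. The reaction may also stall because boron is tied up in the five-membered chelate between O3 and the C4 carbonyl. The fallback masks O3 first and sets out from 11. TsCl and K2CO3 in acetone give 5,7,8-trimethoxy-4-oxo-2-(3,4,5-trimethoxyphenyl)-4H-chromen-3-yl 4-methylbenzenesulfonate F7. AlCl3 in MeCN then cleaves only the chelating 5-methyl ether to give 5-hydroxy-7,8-dimethoxy-4-oxo-2-(3,4,5-trimethoxyphenyl)-4H-chromen-3-yl 4-methylbenzenesulfonate F8. KOH in aqueous MeOH removes the sulfonate, and the route is rejoined at 12.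

**Further compounds**
F1 | step 4 | 2,3,4,6-tetramethoxybenzaldehyde | COc1cc(OC)c(C=O)c(OC)c1OC
F2 | step 4 | 2-(benzyloxy)-3-hydroxy-3-(2,3,4,6-tetramethoxyphenyl)-1-(3,4,5-trimethoxyphenyl)propan-1-one (racemic mixture of diastereomers) | COc1cc(OC)c(C(O)C(OCc2ccccc2)C(=O)c2cc(OC)c(OC)c(OC)c2)c(OC)c1OC
F3 | step 5 | 1-(2-hydroxy-3,4,6-trimethoxyphenyl)ethan-1-one | CC(=O)c1c(OC)cc(OC)c(OC)c1O
F4 | step 5 | (E)-1-(2-hydroxy-3,4,6-trimethoxyphenyl)-3-(3,4,5-trimethoxyphenyl)prop-2-en-1-one | COc1cc(/C=C/C(=O)c2c(OC)cc(OC)c(OC)c2O)cc(OC)c1OC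
F5 | step 5 | 5,7,8-trimethoxy-2-(3,4,5-trimethoxyphenyl)-4H-chromen-4-one | COc1cc(-c2cc(=O)c3c(OC)cc(OC)c(OC)c3o2)cc(OC)c1OC
F6 | step 5 | 2,3-epoxy-5,7,8-trimethoxy-2-(3,4,5-trimethoxyphenyl)chroman-4-one (racemic; the epoxide is necessarily cis-fused) | COc1cc(C23OC2C(=O)c2c(OC)cc(OC)c(OC)c2O3)cc(OC)c1OC
F7 | step 6 | 5,7,8-trimethoxy-4-oxo-2-(3,4,5-trimethoxyphenyl)-4H-chromen-3-yl 4-methylbenzenesulfonate | COc1cc(-c2oc3c(OC)c(OC)cc(OC)c3c(=O)c2OS(=O)(=O)c2ccc(C)cc2)cc(OC)c1OC
F8 | step 6 | 5-hydroxy-7,8-dimethoxy-4-oxo-2-(3,4,5-trimethoxyphenyl)-4H-chromen-3-yl 4-methylbenzenesulfonate | COc1cc(-c2oc3c(OC)c(OC)cc(O)c3c(=O)c2OS(=O)(=O)c2ccc(C)cc2)cc(OC)c1OC
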